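**Plan**

1. Numbering used: ring A = C1–C5 and C10, ring B = C5–C10; C4 carries the gem-dimethyl group, C5 the hydroxyl, C8 a methyl, C9 a methyl and the benzylic carbon C11, C10 the ring-fusion hydrogen.
2. Retrosynthetic cuts, in order: hydroxyquinone (from a 2,3,5,6-tetramethoxyphenyl group); C10–H (from a C1=C10 alkene); C1–C2 (ring A); C2–I (from a vinyl group); C4–C5 (γ-addition of a prenyl metal to a C5 ketone); C5=O and the C1 methylene (from a C10 ketone); last C9–C11 and C8–CH3.
3. Forward: ring B comes from 2-methylcyclohex-2-en-1-one; conjugate methylation and enolate benzylation add the C8 methyl and the aryl fragment; Wittig methylenation and allylic oxidation move the carbonyl to C5; reverse prenylation and hydroiodination build the chain; ring A is closed last, then hydrogenation and quinone unveiling.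
4. Feature used by the key step: C10 lies between two fully substituted carbons, C9 and C5, so a C2 radical can only close 6-endo onto methylene C1, and the C10 radical can only lose hydrogen from C1; the new alkene therefore sits at C1=C10, allylic to the C5 hydroxyl.
5. Stereochemistry: C8 from ligand-controlled copper-catalysed conjugate addition; C9 from alkylation anti to the C8 methyl; C5 from attack on the ketone face anti to the axial arylmethyl group; C10 from hydroxyl-directed hydrogenation (cis ring fusion).

Key step: step 9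

Assumption: the (S,R,R) antipode of the phosphoramidite ligand L is taken to give the (3S) centre in step 3; if the sense of induction is the opposite, its mirror image is used and nothing else changes.

**Step 1**
Reactants: 1 1,2,4,5-tetramethoxybenzene
Product: 3 (2,3,5,6-tetramethoxyphenyl)methanol, via 2,3,5,6-tetramethoxyphenyllithium 2 (not isolated)
Conditions: n-BuLi, TMEDA, THF, 0 °C; then (CH2O)n, 0 °C → rt; then H2O
Reagents that add atoms: paraformaldehyde, as formaldehyde (C=O)
Why: Directed ortho-lithiation at the ring position flanked by two methoxy groups gives 2, which adds to formaldehyde (hydroxymethylation of an aryllithium); no stereocentre is formed.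

**Step 2**
Reactants: 3 (2,3,5,6-tetramethoxyphenyl)methanol
Product: 4 3-(bromomethyl)-1,2,4,5-tetramethoxybenzene
Conditions: PBr3 (0.4 equiv), Et2O, 0 °C
Reagents that add atoms: phosphorus tribromide (BrP(Br)Br)
Why: The electron-rich benzylic alcohol is converted to the bromide through its phosphite ester (nucleophilic substitution by bromide); the bromide is used at once.

**Step 3**
Reactants: 5 2-methylcyclohex-2-en-1-one; 4 3-(bromomethyl)-1,2,4,5-tetramethoxybenzene
Product: 8 (2R,3S)-2,3-dimethyl-2-[(2,3,5,6-tetramethoxyphenyl)methyl]cyclohexan-1-one, via dimethylaluminium enolate 6 (not isolated), via lithium trimethylaluminate enolate 7 (not isolated)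
Conditions: Me3Al, Cu(O2CC4H3S) (2 mol %), ligand L [(S)-1,1′-binaphthyl-2,2′-diyl N,N-bis((R)-1-phenylethyl)phosphoramidite, 4 mol %], Et2O, −30 °C; then MeLi, THF, −30 °C; then 4, DMPU, −30 °C → rt
Reagents that add atoms: trimethylaluminium (C[Al](C)C)
Why: Copper-catalysed asymmetric conjugate addition sets the C8 methyl centre under ligand control, and the enolate, activated as its lithium aluminate, is alkylated at C9 on the face anti to the neighbouring C8 methyl (axial alkylation of a cyclohexanone enolate), so the two methyls come out cis and the arylmethyl group trans to the C8 methyl.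

**Step 4**
Reactants: 8 (2R,3S)-2,3-dimethyl-2-[(2,3,5,6-tetramethoxyphenyl)methyl]cyclohexan-1-one
Product: 9 3-{[(1R,2S)-1,2-dimethyl-6-methylidenecyclohexyl]methyl}-1,2,4,5-tetramethoxybenzene
Conditions: Ph3PCH3Br, KOtBu, toluene, 90 °C
Reagents that add atoms: methyltriphenylphosphonium bromide (C[P+](c1ccccc1)(c1ccccc1)c1ccccc1.[Br-])
Why: Wittig methylenation with excess hot ylide turns the hindered C10 carbonyl into the exocyclic methylene that supplies C1; no stereocentre is touched because C9 is quaternary.

**Step 5**
Reactants: 9 3-{[(1R,2S)-1,2-dimethyl-6-methylidenecyclohexyl]methyl}-1,2,4,5-tetramethoxybenzene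
Product: 10 (3R,4S)-3,4-dimethyl-2-methylidene-3-[(2,3,5,6-tetramethoxyphenyl)methyl]cyclohexan-1-ol (both C1 epimers of the cyclohexanol)
Conditions: SeO2 (0.2 equiv), t-BuOOH, CH2Cl2, rt
Reagents that add atoms: selenium dioxide (O=[Se]=O), turned over by tert-butyl hydroperoxide (CC(C)(C)OO)
Why: Selenium dioxide allylic oxidation (ene reaction, then [2,3]-sigmatropic shift) hydroxylates C5, the only allylic position that carries hydrogen because C9 is quaternary; the new carbinol configuration does not matter since it is removed in step 6.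

**Step 6**
Reactants: 10 (3R,4S)-3,4-dimethyl-2-methylidene-3-[(2,3,5,6-tetramethoxyphenyl)methyl]cyclohexan-1-ol
Product: 11 (3R,4S)-3,4-dimethyl-2-methylidene-3-[(2,3,5,6-tetramethoxyphenyl)methyl]cyclohexan-1-one
Conditions: MnO2 (activated, excess), CH2Cl2, rt
Reagents that add atoms: none
Why: Oxidation of the allylic alcohol with MnO2 gives the 2-methylene ketone under neutral conditions; it is used without storage to avoid hetero-Diels–Alder dimerisation.

**Step 7**
Reactants: 11 (3R,4S)-3,4-dimethyl-2-methylidene-3-[(2,3,5,6-tetramethoxyphenyl)methyl]cyclohexan-1-one; 12 3-methylbut-2-enylmagnesium chloride (Me2C=CHCH2MgCl)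
Product: 13 (1R,3R,4S)-3,4-dimethyl-1-(2-methylbut-3-en-2-yl)-2-methylidene-3-[(2,3,5,6-tetramethoxyphenyl)methyl]cyclohexan-1-ol
Conditions: 12 (1.5 equiv), THF, −78 °C; then H2O at −78 °C
Reagents that add atoms: none
Why: The allylic Grignard reagent adds 1,2 through a six-membered SE2′ transition state and so delivers its γ-carbon (reverse prenylation), creating quaternary C4 and the C5 carbinol; allylic 1,3-strain with the exocyclic methylene should place the large C9 arylmethyl group axial (trans-diaxial to the C8 methyl), where it screens the α face of the carbonyl, so the reagent should attack equatorially from the β face and leave the hydroxyl α, cis to the arylmethyl group.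

**Step 8**
Reactants: 13 (1R,3R,4S)-3,4-dimethyl-1-(2-methylbut-3-en-2-yl)-2-methylidene-3-[(2,3,5,6-tetramethoxyphenyl)methyl]cyclohexan-1-ol
Product: 15 (1R,3R,4S)-1-(4-iodo-2-methylbutan-2-yl)-3,4-dimethyl-2-methylidene-3-[(2,3,5,6-tetramethoxyphenyl)methyl]cyclohexan-1-ol, via alkylzirconocene chloride 14 (not isolated)
Conditions: Cp2Zr(H)Cl (2.5 equiv), THF, rt; then I2, 0 °C; then aq. Na2S2O3
Reagents that add atoms: iodine (II)
Why: Hydrozirconation is selective for the monosubstituted alkene over the methylene flanked by two quaternary carbons and places zirconium on terminal C2; iodinolysis of the C–Zr bond then gives the primary iodide without base, which keeps the γ-iodo alcohol from closing to a tetrahydrofuran.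

**Step 9**
Reactants: 15 (1R,3R,4S)-1-(4-iodo-2-methylbutan-2-yl)-3,4-dimethyl-2-methylidene-3-[(2,3,5,6-tetramethoxyphenyl)methyl]cyclohexan-1-ol
Product: 16 (1R,2S,4aR)-1,2,5,5-tetramethyl-1-[(2,3,5,6-tetramethoxyphenyl)methyl]-1,3,4,5,6,7-hexahydronaphthalen-4a(2H)-ol (C8=C8a alkene of the naphthalene name, i.e. C1=C10)
Conditions: Ph3Sn–Co(dmgH)2(py) (10 mol %; dmgH = dimethylglyoximate monoanion), iPr2NEt (2 equiv), MeCN, blue LEDs, rt
Reagents that add atoms: none
Why: Under light the catalyst enters a cycle in which monovalent cobalt takes up iodide 15 as an alkylcobaloxime, photolysis of the Co–C bond gives the primary C2 radical, this adds to methylene C1, and the tertiary C10 radical is trapped by divalent cobalt and loses a β-hydrogen (dehydrocobaltation), while iPr2NEt deprotonates the cobalt hydride to restart the cycle. The closest known reaction type is the cobaloxime-catalysed, light-driven Heck-type cyclisation of unactivated alkyl iodides onto alkenes. Ring A is closed in the 6-endo-trig mode, because the 5-exo alternative would have to bond to C10, a fully substituted alkene carbon between the quaternary carbons C9 and C5. No stereocentre is formed; C5, C8 and C9 are untouched and C10 stays trigonal for step 10. The step needs endo regioselectivity and a single alkene position, and the same feature secures both: C1 is the only neighbour of C10 that carries hydrogen, so the double bond can only appear at C1=C10, allylic to the C5 hydroxyl. As no hydrogen-atom donor is present, the slow endo closure should not be overtaken by reduction of the radical.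

**Step 10**
Reactants: 16 (1R,2S,4aR)-1,2,5,5-tetramethyl-1-[(2,3,5,6-tetramethoxyphenyl)methyl]-1,3,4,5,6,7-hexahydronaphthalen-4a(2H)-ol
Product: 17 (1R,2S,4aS,8aS)-1,2,5,5-tetramethyl-1-[(2,3,5,6-tetramethoxyphenyl)methyl]octahydronaphthalen-4a(2H)-ol
Conditions: [Ir(cod)(PCy3)(py)]PF6 (10 mol %), H2 (1 atm), CH2Cl2, rt
Reagents that add atoms: none
Why: Hydroxyl-directed hydrogenation: the C5 hydroxyl binds the cationic iridium centre, so both hydrogens should be delivered to the face of C1=C10 that carries it, which sets C10–H cis to the hydroxyl and gives the cis ring fusion.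

**Step 11**
Reactants: 17 (1R,2S,4aS,8aS)-1,2,5,5-tetramethyl-1-[(2,3,5,6-tetramethoxyphenyl)methyl]octahydronaphthalen-4a(2H)-ol
Product: 18 3-{[(1R,2S,4aS,8aS)-4a-hydroxy-1,2,5,5-tetramethyldecahydronaphthalen-1-yl]methyl}-2,5-dimethoxycyclohexa-2,5-diene-1,4-dione
Conditions: ceric ammonium nitrate, (NH4)2Ce(NO3)6 (2.5 equiv), MeCN/H2O, 0 °C
Reagents that add atoms: water (O)
Why: Oxidative demethylation of a para-dimethoxy pair gives the 2,5-dimethoxy-1,4-benzoquinone; either para pair leads to the same quinone, and the tertiary alcohol is inert.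

**Step 12**
Reactants: 18 3-{[(1R,2S,4aS,8aS)-4a-hydroxy-1,2,5,5-tetramethyldecahydronaphthalen-1-yl]methyl}-2,5-dimethoxycyclohexa-2,5-diene-1,4-dione
Product: 19 2-hydroxy-3-{[(1R,2S,4aS,8aS)-4a-hydroxy-1,2,5,5-tetramethyldecahydronaphthalen-1-yl]methyl}-5-methoxycyclohexa-2,5-diene-1,4-dione (CNP0209468.1)
Conditions: 2 M aq. KOH, MeOH, rt; then 1 M HCl to pH 3
Reagents that add atoms: potassium hydroxide ([K+].[OH-])
Why: Vinylogous ester hydrolysis (addition–elimination) should take place at the methoxy group next to the alkyl substituent, which is twisted out of conjugation and so sits on the more electrophilic carbon; the hydroxyquinone anion formed resists a second hydrolysis and acidification gives the target.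

**Compound list**

1 | 1,2,4,5-tetramethoxybenzene | COc1cc(OC)c(OC)cc1OC | starting material
2 | 2,3,5,6-tetramethoxyphenyllithium | [Li]c1c(OC)c(OC)cc(OC)c1OC | intermediate (not isolated)
3 | (2,3,5,6-tetramethoxyphenyl)methanol | COc1cc(OC)c(OC)c(CO)c1OC | intermediate
4 | 3-(bromomethyl)-1,2,4,5-tetramethoxybenzene | COc1cc(OC)c(OC)c(CBr)c1OC | intermediate
5 | 2-methylcyclohex-2-en-1-one | CC1=CCCCC1=O | starting material
6 | dimethylaluminium (3S)-2,3-dimethylcyclohex-1-en-1-olate | C[Al](C)OC1=C(C)[C@@H](C)CCC1 | intermediate (not isolated)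
7 | lithium trimethyl[(3S)-2,3-dimethylcyclohex-1-en-1-olato]aluminate | [Li+].C[Al-](C)(C)OC1=C(C)[C@@H](C)CCC1 | intermediate (not isolated)
8 | (2R,3S)-2,3-dimethyl-2-[(2,3,5,6-tetramethoxyphenyl)methyl]cyclohexan-1-one | COc1cc(OC)c(OC)c(C[C@]2(C)[C@@H](C)CCCC2=O)c1OC | intermediate
9 | 3-{[(1R,2S)-1,2-dimethyl-6-methylidenecyclohexyl]methyl}-1,2,4,5-tetramethoxybenzene | COc1cc(OC)c(OC)c(C[C@]2(C)[C@@H](C)CCCC2=C)c1OC | intermediate
10 | (3R,4S)-3,4-dimethyl-2-methylidene-3-[(2,3,5,6-tetramethoxyphenyl)methyl]cyclohexan-1-ol (carbinol epimers) | COc1cc(OC)c(OC)c(C[C@]2(C)[C@@H](C)CCC(O)C2=C)c1OC | intermediate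
11 | (3R,4S)-3,4-dimethyl-2-methylidene-3-[(2,3,5,6-tetramethoxyphenyl)methyl]cyclohexan-1-one | COc1cc(OC)c(OC)c(C[C@]2(C)[C@@H](C)CCC(=O)C2=C)c1OC | intermediate
12 | 3-methylbut-2-enylmagnesium chloride | CC(C)=CC[Mg]Cl | starting material
13 | (1R,3R,4S)-3,4-dimethyl-1-(2-methylbut-3-en-2-yl)-2-methylidene-3-[(2,3,5,6-tetramethoxyphenyl)methyl]cyclohexan-1-ol | COc1cc(OC)c(OC)c(C[C@]2(C)[C@@H](C)CC[C@@](O)(C(C)(C)C=C)C2=C)c1OC | intermediate
14 | adduct of 13 carrying Cp2Zr(Cl) on terminal C2 and Cp2Zr(Cl) on the C5 oxygen | COc1cc(OC)c(OC)c(C[C@]2(C)[C@@H](C)CC[C@@](O[Zr](Cl)(C3C=CC=C3)C3C=CC=C3)(C(C)(C)CC[Zr](Cl)(C3C=CC=C3)C3C=CC=C3)C2=C)c1OC | intermediate (not isolated)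
15 | (1R,3R,4S)-1-(4-iodo-2-methylbutan-2-yl)-3,4-dimethyl-2-methylidene-3-[(2,3,5,6-tetramethoxyphenyl)methyl]cyclohexan-1-ol | COc1cc(OC)c(OC)c(C[C@]2(C)[C@@H](C)CC[C@@](O)(C(C)(C)CCI)C2=C)c1OC | intermediate
16 | (1R,2S,4aR)-1,2,5,5-tetramethyl-1-[(2,3,5,6-tetramethoxyphenyl)methyl]-1,3,4,5,6,7-hexahydronaphthalen-4a(2H)-ol | COc1cc(OC)c(OC)c(C[C@]2(C)[C@@H](C)CC[C@]3(O)C2=CCCC3(C)C)c1OC | intermediate
17 | (1R,2S,4aS,8aS)-1,2,5,5-tetramethyl-1-[(2,3,5,6-tetramethoxyphenyl)methyl]octahydronaphthalen-4a(2H)-ol | COc1cc(OC)c(OC)c(C[C@]2(C)[C@@H](C)CC[C@]3(O)[C@H]2CCCC3(C)C)c1OC | intermediate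
18 | 3-{[(1R,2S,4aS,8aS)-4a-hydroxy-1,2,5,5-tetramethyldecahydronaphthalen-1-yl]methyl}-2,5-dimethoxycyclohexa-2,5-diene-1,4-dione | COC1=CC(=O)C(OC)=C(C[C@]2(C)[C@@H](C)CC[C@]3(O)[C@H]2CCCC3(C)C)C1=O | intermediate
19 | 2-hydroxy-3-{[(1R,2S,4aS,8aS)-4a-hydroxy-1,2,5,5-tetramethyldecahydronaphthalen-1-yl]methyl}-5-methoxycyclohexa-2,5-diene-1,4-dione | COC1=CC(=O)C(O)=C(C[C@]2(C)[C@@H](C)CC[C@]3(O)[C@H]2CCCC3(C)C)C1=O | target

**Step count**

Total: 12 steps. Longest linear sequence: 12 steps (from 1; 10 steps from 5).

**Steps most likely to fail**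

Step 7. The reagent may attack both faces of the C5 carbonyl if the axial preference of the arylmethyl group is weak, and conjugate addition at C1 or attack through the α-carbon of the allyl reagent may compete. Fallback, from 11 back to 13: stereocontrol is moved from the substrate to a chiral catalyst. The prenyl group is delivered by allylboration with 4,4,5,5-tetramethyl-2-(3-methylbut-2-enyl)-1,3,2-dioxaborolane in the presence of one antipode of 3,3′-dibromo-1,1′-bi-2-naphthol (toluene, tert-butanol additive, low temperature). The closed chair transition state allows only 1,2-addition through the γ-carbon, and the diol antipode is chosen so that it adds to the β face. This fallback makes no new compound (F0).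

Step 9. The 6-endo closure is slow, so the uncyclised alkylcobalt species may lose cobalt hydride first (which returns diene 13), or the radical may be lost by hydrogen abstraction from the amine or solvent. Fallback, from 15 to 16, by a degenerative xanthate-transfer radical chain in place of cobalt catalysis. Iodide 15 is displaced with KSC(S)OEt in acetone to give O-ethyl S-{3-[(1R,3R,4S)-1-hydroxy-3,4-dimethyl-2-methylidene-3-(2,3,5,6-tetramethoxybenzyl)cyclohexyl]-3-methylbutyl} carbonodithioate F1. Dilauroyl peroxide in refluxing 1,2-dichloroethane then starts the chain, in which reversible xanthate exchange stores the C2 radical long enough for the same 6-endo closure. The C10 radical picks up the xanthate group to give the tertiary C10 xanthate of the cis- or trans-fused decalin, O-ethyl S-[4a-hydroxy-decalin-8a-yl] carbonodithioate F2. On further heating (chlorobenzene, reflux) F2 should undergo Chugaev-type syn-elimination, which again can only take hydrogen from C1 and gives 16.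

Step 10. The hindered tertiary hydroxyl, flanked by the gem-dimethyl carbon, may fail to hold iridium on the α face of the trisubstituted alkene, so that hydrogenation stalls or loses facial control. Fallback, from 16 to 17, by silicon-tethered delivery of hydrogen. Alcohol 16 is silylated with Me2SiHCl and Et3N to give the dimethylsilyl ether F3. Intramolecular hydrosilylation with Pt2[(CH2=CHSiMe2)2O]3 (zerovalent platinum, toluene, 60 °C) should close the bridged 1-oxa-2-silacyclopentane F4 in the 5-endo mode; silicon goes to C1 and hydrogen to C10 on the face of the tether, i.e. cis to the C5 oxygen. Protodesilylation of the C1–Si bond (KOtBu, 18-crown-6, wet DMSO, 80 °C) then gives 17.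

**Further compounds**

F0 | step 7 | none | none
F1 | step 9 | O-ethyl S-{3-[(1R,3R,4S)-1-hydroxy-3,4-dimethyl-2-methylidene-3-(2,3,5,6-tetramethoxybenzyl)cyclohexyl]-3-methylbutyl} carbonodithioate | COc1cc(OC)c(OC)c(C[C@]2(C)[C@@H](C)CC[C@@](O)(C(C)(C)CCSC(=S)OCC)C2=C)c1OC
F2 | step 9 | O-ethyl S-[(1R,2S,4aR)-4a-hydroxy-1,2,5,5-tetramethyl-1-(2,3,5,6-tetramethoxybenzyl)octahydronaphthalen-8a(1H)-yl] carbonodithioate (C8a epimers) | COc1cc(OC)c(OC)c(C[C@]2(C)[C@@H](C)CC[C@]3(O)C2(SC(=S)OCC)CCCC3(C)C)c1OC
F3 | step 10 | dimethylsilyl ether of 16 | COc1cc(OC)c(OC)c(C[C@]2(C)[C@@H](C)CC[C@]3(O[SiH](C)C)C2=CCCC3(C)C)c1OC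
F4 | step 10 | bridged 1-oxa-2-silacyclopentane with O–SiMe2 joining C5 (oxygen) and C1 (silicon), C10–H cis to the oxygen | COc1cc(OC)c(OC)c(C[C@]2(C)[C@@H](C)CC[C@]3(O[Si]4(C)C)[C@H]2[C@@H]4CCC3(C)C)c1OC
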